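**Plan**

- Numbering: drimane-type (ring A = C1–C5 + C10, ring B = C5–C10, C11 on C9, chain C12–C22); β is the face of the C10 methyl. The target is cis-fused (H5 and the C10 methyl both β).
- Cuts, in order: C12–C13 (B-alkyl Suzuki–Miyaura of a 9-vinyl carbinol with an (E)-alkenyl iodide); the C8 carbinol back to a Δ7-6-ketone (Wharton transposition); then C1–C10 and C4–C5 together, as a [4+2] between a ring B 3-methylcyclohex-2-enone and allylidenecyclopropane.
- Enabling feature: C5=C10 lies in ring B next to C6, so a C6 carbonyl makes it a dienophile whose β-carbon already carries the C10 methyl. H5 and the C10 methyl are cis in the target, which is what suprafacial addition gives. The C4 gem-dimethyl is carried as a spirocyclopropane (s-cis diene), and the C6 oxygen is later moved to C8.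
- Forward: ring B (arene hydrogenation to a meso ketone, desymmetrised) → ring A (Diels–Alder) → C8 carbinol → gem-dimethyl → chain.
- Stereochemistry: C9 from chiral lithium amide desymmetrisation; C10 and C5 from cycloaddition anti to the C9/C8 substituents; C8 from α-face epoxidation then Wharton; chain E-olefins from (E)-geranylacetone and syn-carboalumination.

Key step: step 7

Assumption: the (S,S)-amide is taken to remove the proton on the CH2 next to the 3R centre of meso ketone 5, by analogy with simple cis-3,5-dimethylcyclohexanones; if the sense is opposite on this substrate, the (R,R)-amine is used.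

**Route**

Step 1
Reactants: 1 methyl 4-hydroxy-2,6-dimethylbenzoate
Product: 2 methyl all-cis-4-hydroxy-2,6-dimethylcyclohexane-1-carboxylate (meso)
Conditions: H2 (70 atm), Rh/Al2O3 (5 wt %), MeOH, 50 °C
Reagents that add atoms: none
Why: Heterogeneous arene hydrogenation over rhodium adds all hydrogens to one face of the adsorbed ring and spares the ester, so the ester, both methyls and the hydroxyl should end up all-cis in a meso cyclohexane (the carbinol configuration is lost in step 3 anyway).

Step 2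
Reactants: 2 methyl all-cis-4-hydroxy-2,6-dimethylcyclohexane-1-carboxylate (meso)
Product: 3 all-cis-4-(hydroxymethyl)-3,5-dimethylcyclohexan-1-ol (meso)
Conditions: LiAlH4, THF, 0 → 25 °C
Reagents that add atoms: none
Why: LiAlH4 reduces the ester to the primary alcohol without touching the stereocentres.

Step 3
Reactants: 3 all-cis-4-(hydroxymethyl)-3,5-dimethylcyclohexan-1-ol (meso)
Product: 4 all-cis-4-(hydroxymethyl)-3,5-dimethylcyclohexan-1-one (meso)
Conditions: NaOCl (aq, 1.1 equiv), AcOH, 20 °C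
Reagents that add atoms: none
Why: Hypochlorite in acetic acid oxidises secondary alcohols much faster than primary ones, which gives the meso hydroxy ketone chemoselectively.

Step 4
Reactants: 4 all-cis-4-(hydroxymethyl)-3,5-dimethylcyclohexan-1-one (meso)
Product: 5 all-cis-4-[(tert-butyldimethylsilyloxy)methyl]-3,5-dimethylcyclohexan-1-one (meso)
Conditions: TBSCl, imidazole, DMF, 25 °C
Reagents that add atoms: tert-butyldimethylsilyl chloride CC(C)(C)[Si](C)(C)Cl
Why: Standard silylation protects the only hydroxyl as a robust ether that tolerates amide bases, the Lewis acid and the later basic and reductive steps.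

Step 5
Reactants: 5 all-cis-4-[(tert-butyldimethylsilyloxy)methyl]-3,5-dimethylcyclohexan-1-one (meso)
Product: 7 (4S,5S)-4-[(tert-butyldimethylsilyloxy)methyl]-3,5-dimethylcyclohex-2-en-1-one, via trimethylsilyl enol ether 6 (not isolated)
Conditions: (S,S)-bis(1-phenylethyl)amine, n-BuLi, THF, −78 °C; TMSCl (in situ quench), −100 → −78 °C; then Pd(OAc)2 (10 mol %), O2 (1 atm), DMSO, 25 °C
Reagents that add atoms: none
Why: Enantioselective deprotonation of the meso ketone by the C2-symmetric chiral lithium amide with in situ silyl trapping distinguishes the two enantiotopic α-CH2 groups and thereby fixes the absolute configuration of C9 (and through it of every later centre), and aerobic Saegusa–Ito oxidation of the enol silane then places the C5=C10 double bond under the methyl group.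

Step 6
Reactants: 8 cyclopropyltriphenylphosphonium bromide; 9 acrolein
Product: 11 allylidenecyclopropane (prop-2-en-1-ylidenecyclopropane), via cyclopropylidene ylide 10 (not isolated)
Conditions: NaH, bis(2-methoxyethyl) ether, 60 °C; then 9, 0 → 25 °C; product distilled from the mixture
Reagents that add atoms: none
Why: Wittig olefination of acrolein with the cyclopropylidene ylide gives the volatile diene in which the future C4 methyl groups are tied back as a three-membered ring.

Step 7
Reactants: 7 (4S,5S)-4-[(tert-butyldimethylsilyloxy)methyl]-3,5-dimethylcyclohex-2-en-1-one; 11 allylidenecyclopropane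
Product: 12 cis-fused C4-spirocyclopropyl Δ2-octal-6-one (10β-CH3; 5β-H; 9β-CH2OTBS; 8β-CH3)
Conditions: EtAlCl2 (1.2 equiv), 11 (4 equiv), toluene, −40 → 0 °C
Reagents that add atoms: none
Why: Proposed new method: EtAlCl2 bound to the C6 carbonyl lowers the LUMO of the C5=C10 enone and the s-cis diene adds in an asynchronous concerted [4+2] in which the unsubstituted CH2 terminus (largest HOMO coefficient) bonds to the β-carbon C10 ahead of the cyclopropylidene carbon bonding to C5, the relief of methylenecyclopropane strain (about 13 kcal/mol) helping to pay for the congested C4–C5 bond; the closest known reaction types are the AlCl3-promoted Diels–Alder reactions of 3-methylcyclohex-2-enones with simple 1,3-dienes and the thermal cycloadditions of allylidenecyclopropane with unhindered enones and quinones, the combination on a β,β-disubstituted enone being without precedent. Ring A is closed by intermolecular [4+2] cycloaddition with both σ bonds formed on one face of the enone, which is why the ring fusion must be cis. C10 and C5 are set by the face of attack: the C9 CH2OTBS group is held pseudoaxial by allylic strain against the C10 methyl and, together with the cis C8 methyl, shields the β face, so the diene should add from the α face and leave the C10 methyl and H5 β. Regioselectivity (C1 to C10, C4 to C5) follows the ortho rule for a 1-alkylidene-substituted diene and is reinforced sterically because the alternative would join two fully substituted carbons, while endo/exo selectivity is irrelevant because neither diene terminus is stereogenic. The step needs cycloaddition to outrun acid-induced opening of the cyclopropane, which the proton-scavenging alkylaluminium chloride and the low temperature are meant to secure, and it needs the kinetic cis adduct to survive, which a quench at 0 °C is meant to secure.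

Step 8
Reactants: 12 cis-fused C4-spirocyclopropyl Δ2-octal-6-one (10β-CH3; 5β-H; 9β-CH2OTBS; 8β-CH3)
Product: 14 cis-fused C4-spirocyclopropyl Δ2,Δ7-dien-6-one (10β-CH3; 5β-H; 9β-CH2OTBS; 8-CH3), via trimethylsilyl dienol ether 13 (not isolated)
Conditions: LiN(i-Pr)2, TMSCl, THF, −78 °C; then Pd(OAc)2 (10 mol %), O2 (1 atm), DMSO, 25 °C
Reagents that add atoms: none
Why: Kinetic deprotonation takes the C7 methylene proton (H5 is flanked by two quaternary carbons) and Saegusa–Ito oxidation can only dehydrogenate towards C8, since C4 and C10 carry no hydrogen, so the Δ7-6-ketone should form as a single regioisomer with C5 untouched.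

Step 9
Reactants: 14 cis-fused C4-spirocyclopropyl Δ2,Δ7-dien-6-one (10β-CH3; 5β-H; 9β-CH2OTBS; 8-CH3)
Product: 15 7α,8α-epoxy-6-ketone (C4-spirocyclopropyl; Δ2; 10β-CH3; 5β-H; 9β-CH2OTBS; 8β-CH3)
Conditions: H2O2 (30 % aq), NaOH (0.3 equiv), MeOH, 0 °C
Reagents that add atoms: hydrogen peroxide OO
Why: Weitz–Scheffer nucleophilic epoxidation: hydroperoxide adds to C8 anti to the pseudoaxial C9 CH2OTBS group, that is from the α face, and the enolate closes the oxirane on the same face, which sets the C8–O bond α.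

Step 10
Reactants: 15 7α,8α-epoxy-6-ketone (C4-spirocyclopropyl; Δ2; 10β-CH3; 5β-H; 9β-CH2OTBS; 8β-CH3)
Product: 16 Δ2,Δ6-dien-8α-ol (C4-spirocyclopropyl; 10β-CH3; 5β-H; 9β-CH2OTBS; 8β-CH3)
Conditions: N2H4·H2O (3 equiv), AcOH (0.2 equiv), MeOH, 0 → 25 °C
Reagents that add atoms: none
Why: Wharton transposition: the epoxy hydrazone fragments with loss of N2 to the allylic alcohol, so the C6 oxygen that activated the dienophile is removed while the C8–O bond, which is not broken, keeps its α configuration.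

Step 11
Reactants: 16 Δ2,Δ6-dien-8α-ol (C4-spirocyclopropyl; 10β-CH3; 5β-H; 9β-CH2OTBS; 8β-CH3)
Product: 17 saturated C4-spirocyclopropyl cis-decalin-8α-ol (10β-CH3; 5β-H; 9β-CH2OTBS; 8β-CH3)
Conditions: 2-nitrobenzenesulfonylhydrazide (6 equiv), Et3N, CH2Cl2, 25 °C
Reagents that add atoms: none
Why: Diimide transfers H2 in a concerted syn fashion to the two cis-disubstituted ring alkenes and, unlike metal-catalysed hydrogenation, cannot cleave the allylic C–O bond or open the vinylcyclopropane.

Step 12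
Reactants: 17 saturated C4-spirocyclopropyl cis-decalin-8α-ol (10β-CH3; 5β-H; 9β-CH2OTBS; 8β-CH3)
Product: 19 (1S,2R,4aR,8aS)-1-(hydroxymethyl)-2,5,5,8a-tetramethyldecahydronaphthalen-2-ol, via gem-dimethyl silyl ether 18 (not isolated)
Conditions: H2 (4 atm), PtO2, AcOH, 25 °C; then H2O added (AcOH/H2O 4:1), 40 °C
Reagents that add atoms: none
Why: Hydrogenolysis of a spirocyclopropane over PtO2 in acetic acid cleaves the least hindered CH2–CH2 bond and so unveils the C4 gem-dimethyl group, and the aqueous acetic acid then removes the primary silyl ether.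

Step 13
Reactants: 19 (1S,2R,4aR,8aS)-1-(hydroxymethyl)-2,5,5,8a-tetramethyldecahydronaphthalen-2-ol
Product: 20 (1R,2R,4aR,8aS)-2-hydroxy-2,5,5,8a-tetramethyldecahydronaphthalene-1-carbaldehyde
Conditions: Dess–Martin periodinane, pyridine, CH2Cl2, 0 → 25 °C
Reagents that add atoms: none
Why: Dess–Martin oxidation converts the primary alcohol into the aldehyde under buffered non-basic conditions, the tertiary alcohol being inert and C9 not being epimerised.

Step 14
Reactants: 20 (1R,2R,4aR,8aS)-2-hydroxy-2,5,5,8a-tetramethyldecahydronaphthalene-1-carbaldehyde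
Product: 21 (1R,2R,4aR,8aS)-1-ethenyl-2,5,5,8a-tetramethyldecahydronaphthalen-2-ol
Conditions: Ph3PCH3Br (1.5 equiv), KN(SiMe3)2 (1.4 equiv), THF, 0 °C; then 20, −78 → 0 °C
Reagents that add atoms: methyltriphenylphosphonium bromide C[P+](c1ccccc1)(c1ccccc1)c1ccccc1.[Br-]
Why: Wittig methylenation; the non-stabilised ylide is a weaker base than a tertiary alkoxide and is kept free of excess amide base, so the β-hydroxy aldehyde should be olefinated without retro-aldol cleavage or epimerisation at C9.

Step 15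
Reactants: 22 (E)-geranylacetone ((5E)-6,10-dimethylundeca-5,9-dien-2-one)
Product: 24 (5E)-6,10-dimethylundeca-5,9-dien-1-yne, via enol phosphate 23 (not isolated)
Conditions: LiN(i-Pr)2 (1.05 equiv), THF, −78 °C; ClP(O)(OEt)2, −78 → 25 °C; then LiN(i-Pr)2 (2.3 equiv), −78 → 25 °C; H2O
Reagents that add atoms: none
Why: Kinetic enolisation of the methyl ketone on the methyl side, O-phosphorylation and double elimination (methyl ketone to terminal alkyne) leave the (E)-trisubstituted olefin untouched.

Step 16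
Reactants: 24 (5E)-6,10-dimethylundeca-5,9-dien-1-yne
Product: 26 (1E,5E)-1-iodo-2,6,10-trimethylundeca-1,5,9-triene, via alkenylalane 25 (not isolated)
Conditions: Me3Al (2 equiv), Cp2ZrCl2 (0.25 equiv), CH2Cl2, 0 → 25 °C; then I2, THF, −30 → 0 °C
Reagents that add atoms: trimethylaluminium C[Al](C)C; iodine II
Why: Negishi zirconium-catalysed carboalumination adds methyl and aluminium syn across the alkyne with aluminium at the terminal carbon, and iodinolysis with retention gives the (E)-alkenyl iodide.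

Step 17
Reactants: 21 (1R,2R,4aR,8aS)-1-ethenyl-2,5,5,8a-tetramethyldecahydronaphthalen-2-ol; 26 (1E,5E)-1-iodo-2,6,10-trimethylundeca-1,5,9-triene
Product: 28 (1R,2R,4aR,8aS)-2,5,5,8a-tetramethyl-1-[(3E,7E)-4,8,12-trimethyltrideca-3,7,11-trien-1-yl]decahydronaphthalen-2-ol (target), via alkylborane 27 (not isolated)
Conditions: 9-BBN (2.5 equiv), THF, 25 → 50 °C; then 26, Pd(dppf)Cl2 (5 mol %), AsPh3, Cs2CO3 (aq), DMF, 25 °C
Reagents that add atoms: none
Why: B-alkyl Suzuki–Miyaura coupling: 9-BBN hydroborates the vinyl group at its terminus (the first equivalent is consumed by the tertiary hydroxyl as a borinate that is hydrolysed on work-up) and palladium-catalysed coupling with the alkenyl iodide proceeds with retention of the E geometry, forming C12–C13 without touching any stereocentre.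

**Compound list**

1 | methyl 4-hydroxy-2,6-dimethylbenzoate | COC(=O)c1c(C)cc(O)cc1C | starting material
2 | methyl all-cis-4-hydroxy-2,6-dimethylcyclohexane-1-carboxylate (meso; 2R,6S) | COC(=O)[C@@H]1[C@H](C)C[C@H](O)C[C@@H]1C | intermediate
3 | all-cis-4-(hydroxymethyl)-3,5-dimethylcyclohexan-1-ol (meso; 3R,5S) | OC[C@@H]1[C@H](C)C[C@H](O)C[C@@H]1C | intermediate
4 | all-cis-4-(hydroxymethyl)-3,5-dimethylcyclohexan-1-one (meso; 3R,5S) | OC[C@@H]1[C@H](C)CC(=O)C[C@@H]1C | intermediate
5 | all-cis-4-[(tert-butyldimethylsilyloxy)methyl]-3,5-dimethylcyclohexan-1-one (meso; 3R,5S) | CC(C)(C)[Si](C)(C)OC[C@@H]1[C@H](C)CC(=O)C[C@@H]1C | intermediate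
6 | (3S,4S,5S)-4-[(tert-butyldimethylsilyloxy)methyl]-3,5-dimethyl-1-(trimethylsilyloxy)cyclohex-1-ene | CC(C)(C)[Si](C)(C)OC[C@@H]1[C@H](C)C=C(O[Si](C)(C)C)C[C@@H]1C | intermediate
7 | (4S,5S)-4-[(tert-butyldimethylsilyloxy)methyl]-3,5-dimethylcyclohex-2-en-1-one (CH2OTBS and 5-CH3 cis) | CC(C)(C)[Si](C)(C)OC[C@@H]1C(C)=CC(=O)C[C@@H]1C | intermediate
8 | cyclopropyltriphenylphosphonium bromide | [Br-].C1CC1[P+](c1ccccc1)(c1ccccc1)c1ccccc1 | starting material
9 | acrolein | C=CC=O | starting material
10 | cyclopropylidene(triphenyl)phosphorane | C1CC1=P(c1ccccc1)(c1ccccc1)c1ccccc1 | intermediate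
11 | allylidenecyclopropane (prop-2-en-1-ylidenecyclopropane) | C=CC=C1CC1 | intermediate
12 | cis-fused C4-spirocyclopropyl Δ2-octal-6-one (10β-CH3; 5β-H; 9β-CH2OTBS; 8β-CH3) | CC(C)(C)[Si](C)(C)OC[C@@H]1[C@@]2(C)CC=CC3(CC3)[C@H]2C(=O)C[C@@H]1C | intermediate
13 | C6 trimethylsilyl dienol ether of 12 (Δ2,Δ6; 6-OTMS) | CC(C)(C)[Si](C)(C)OC[C@@H]1[C@@]2(C)CC=CC3(CC3)[C@H]2C(O[Si](C)(C)C)=C[C@@H]1C | intermediate
14 | cis-fused C4-spirocyclopropyl Δ2,Δ7-dien-6-one (10β-CH3; 5β-H; 9β-CH2OTBS; 8-CH3) | CC(C)(C)[Si](C)(C)OC[C@@H]1[C@@]2(C)CC=CC3(CC3)[C@H]2C(=O)C=C1C | intermediate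
15 | 7α,8α-epoxy-6-ketone (C4-spirocyclopropyl; Δ2; 10β-CH3; 5β-H; 9β-CH2OTBS; 8β-CH3) | CC(C)(C)[Si](C)(C)OC[C@@H]1[C@@]2(C)CC=CC3(CC3)[C@H]2C(=O)[C@H]4O[C@@]14C | intermediate
16 | Δ2,Δ6-dien-8α-ol (C4-spirocyclopropyl; 10β-CH3; 5β-H; 9β-CH2OTBS; 8β-CH3) | CC(C)(C)[Si](C)(C)OC[C@@H]1[C@@]2(C)CC=CC3(CC3)[C@H]2C=C[C@@]1(C)O | intermediate
17 | saturated C4-spirocyclopropyl cis-decalin-8α-ol (10β-CH3; 5β-H; 9β-CH2OTBS; 8β-CH3) | CC(C)(C)[Si](C)(C)OC[C@@H]1[C@@]2(C)CCCC3(CC3)[C@H]2CC[C@@]1(C)O | intermediate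
18 | (1S,2R,4aR,8aS)-1-[(tert-butyldimethylsilyloxy)methyl]-2,5,5,8a-tetramethyldecahydronaphthalen-2-ol | CC(C)(C)[Si](C)(C)OC[C@@H]1[C@@]2(C)CCCC(C)(C)[C@H]2CC[C@@]1(C)O | intermediate
19 | (1S,2R,4aR,8aS)-1-(hydroxymethyl)-2,5,5,8a-tetramethyldecahydronaphthalen-2-ol | OC[C@@H]1[C@@]2(C)CCCC(C)(C)[C@H]2CC[C@@]1(C)O | intermediate
20 | (1R,2R,4aR,8aS)-2-hydroxy-2,5,5,8a-tetramethyldecahydronaphthalene-1-carbaldehyde | O=C[C@@H]1[C@@]2(C)CCCC(C)(C)[C@H]2CC[C@@]1(C)O | intermediate
21 | (1R,2R,4aR,8aS)-1-ethenyl-2,5,5,8a-tetramethyldecahydronaphthalen-2-ol | C=C[C@@H]1[C@@]2(C)CCCC(C)(C)[C@H]2CC[C@@]1(C)O | intermediate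
22 | (E)-geranylacetone ((5E)-6,10-dimethylundeca-5,9-dien-2-one) | CC(C)=CCC/C(C)=C/CCC(C)=O | starting material
23 | diethyl (5E)-6,10-dimethylundeca-1,5,9-trien-2-yl phosphate | CC(C)=CCC/C(C)=C/CCC(=C)OP(=O)(OCC)OCC | intermediate
24 | (5E)-6,10-dimethylundeca-5,9-dien-1-yne | CC(C)=CCC/C(C)=C/CCC#C | intermediate
25 | dimethyl[(1E,5E)-2,6,10-trimethylundeca-1,5,9-trien-1-yl]alane | CC(C)=CCC/C(C)=C/CC/C(C)=C/[Al](C)C | intermediate
26 | (1E,5E)-1-iodo-2,6,10-trimethylundeca-1,5,9-triene | CC(C)=CCC/C(C)=C/CC/C(C)=C/I | intermediate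
27 | (1R,2R,4aR,8aS)-1-[2-(9-borabicyclo[3.3.1]nonan-9-yl)ethyl]-2,5,5,8a-tetramethyldecahydronaphthalen-2-ol | B1(CC[C@@H]2[C@@]3(C)CCCC(C)(C)[C@H]3CC[C@@]2(C)O)C4CCCC1CCC4 | intermediate
28 | (1R,2R,4aR,8aS)-2,5,5,8a-tetramethyl-1-[(3E,7E)-4,8,12-trimethyltrideca-3,7,11-trien-1-yl]decahydronaphthalen-2-ol | CC(C)=CCC/C(C)=C/CC/C(C)=C/CC[C@@H]1[C@@]2(C)CCCC(C)(C)[C@H]2CC[C@@]1(C)O | target

**Totals**

Total step count: 17. Longest linear sequence: 14 (steps 1–5, 7–14, 17).

**Steps most likely to fail**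

1. Step 7 (labelled step). The risk is Lewis-acid-induced opening or oligomerisation of the cyclopropylidene diene before it adds to the sluggish β,β-disubstituted enone, and epimerisation of the adduct at C5. Fallback with known chemistry, setting out from 7: the triflimide-catalysed [4+2] (Mukaiyama–Michael/Michael sequence) of hindered 2-silyloxy dienes with β-substituted cycloalkenones. The diene is 4-methyl-2-(trimethylsilyloxy)penta-1,3-diene F1 (from mesityl oxide, LiN(i-Pr)2, TMSCl). With Tf2NH (10 mol %) in CH2Cl2 at −78 °C it should give the cis-fused 4,4-dimethyl adduct as its C2 trimethylsilyl enol ether F2. CsF/PhNTf2 converts this into the C2 enol triflate F3, and Pd(OAc)2/PPh3/HCO2H/Bu3N reduces that to the Δ2-6-ketone F4, the 4,4-dimethyl analogue of 12. The operations of steps 8–10 then lead through the trimethylsilyl dienol ether F5, the Δ2,Δ7-dien-6-one F6 and the 7α,8α-epoxy ketone F7 to the Δ2,Δ6-dien-8α-ol F8. Diimide reduction (conditions of step 11) gives 18, where the route is rejoined; the aqueous acetic acid stage of step 12 then gives 19, and no cyclopropane hydrogenolysis is needed.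

2. Step 9. The risk is poor facial selectivity of hydroperoxide addition at C8, or base-mediated epimerisation at C5 (α' to the enone) into the trans-fused series. Fallback, setting out from 14: NaBH4/CeCl3 should reduce the carbonyl from the β face (the α face of C6 is screened by C4) to the 6α-allylic alcohol F9. Hydroxyl-directed epoxidation (VO(acac)2, t-BuOOH) delivers oxygen syn to the hydroxyl to give the 7α,8α-epoxy-6α-ol F10. Dess–Martin oxidation then returns to 15 without exposure to base.

3. Step 14. The risk is retro-aldol cleavage of the β-hydroxy aldehyde or epimerisation at C9 under the basic ylide. Fallback, setting out from 19: both hydroxyls are silylated (Et3SiOTf, 2,6-lutidine) to the bis(triethylsilyl) ether F11. Swern conditions oxidise the primary triethylsilyl ether directly to the 8-O-triethylsilyl aldehyde F12, which can no longer undergo retro-aldol cleavage. Methylenation gives the 8-O-triethylsilyl vinyl compound F13, and Bu4NF returns to 21.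

**Further compounds**

F1 | step 7 | 4-methyl-2-(trimethylsilyloxy)penta-1,3-diene | C=C(O[Si](C)(C)C)C=C(C)C
F2 | step 7 | cis-fused 4,4-dimethyl adduct, C2 trimethylsilyl enol ether (Δ2; 6-one; 10β-CH3; 5β-H; 9β-CH2OTBS; 8β-CH3) | CC(C)(C)[Si](C)(C)OC[C@@H]1[C@@]2(C)CC(O[Si](C)(C)C)=CC(C)(C)[C@H]2C(=O)C[C@@H]1C
F3 | step 7 | C2 enol triflate of the 4,4-dimethyl adduct | CC(C)(C)[Si](C)(C)OC[C@@H]1[C@@]2(C)CC(OS(=O)(=O)C(F)(F)F)=CC(C)(C)[C@H]2C(=O)C[C@@H]1C
F4 | step 7 | cis-fused 4,4-dimethyl Δ2-octal-6-one (10β-CH3; 5β-H; 9β-CH2OTBS; 8β-CH3) | CC(C)(C)[Si](C)(C)OC[C@@H]1[C@@]2(C)CC=CC(C)(C)[C@H]2C(=O)C[C@@H]1C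
F5 | step 7 | C6 trimethylsilyl dienol ether of F4 | CC(C)(C)[Si](C)(C)OC[C@@H]1[C@@]2(C)CC=CC(C)(C)[C@H]2C(O[Si](C)(C)C)=C[C@@H]1C
F6 | step 7 | 4,4-dimethyl Δ2,Δ7-dien-6-one | CC(C)(C)[Si](C)(C)OC[C@@H]1[C@@]2(C)CC=CC(C)(C)[C@H]2C(=O)C=C1C
F7 | step 7 | 4,4-dimethyl 7α,8α-epoxy-Δ2-6-ketone | CC(C)(C)[Si](C)(C)OC[C@@H]1[C@@]2(C)CC=CC(C)(C)[C@H]2C(=O)[C@H]3O[C@@]13C
F8 | step 7 | 4,4-dimethyl Δ2,Δ6-dien-8α-ol | CC(C)(C)[Si](C)(C)OC[C@@H]1[C@@]2(C)CC=CC(C)(C)[C@H]2C=C[C@@]1(C)O
F9 | step 9 | 6α-hydroxy-Δ2,Δ7-diene (C4-spirocyclopropyl; 9β-CH2OTBS) | CC(C)(C)[Si](C)(C)OC[C@@H]1[C@@]2(C)CC=CC3(CC3)[C@H]2[C@@H](O)C=C1C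
F10 | step 9 | 7α,8α-epoxy-6α-ol (C4-spirocyclopropyl; Δ2; 9β-CH2OTBS) | CC(C)(C)[Si](C)(C)OC[C@@H]1[C@@]2(C)CC=CC3(CC3)[C@H]2[C@@H](O)[C@H]4O[C@@]14C
F11 | step 14 | bis(triethylsilyl) ether of 19 | CC[Si](CC)(CC)OC[C@@H]1[C@@]2(C)CCCC(C)(C)[C@H]2CC[C@@]1(C)O[Si](CC)(CC)CC
F12 | step 14 | 8-O-triethylsilyl ether of aldehyde 20 | O=C[C@@H]1[C@@]2(C)CCCC(C)(C)[C@H]2CC[C@@]1(C)O[Si](CC)(CC)CC
F13 | step 14 | 8-O-triethylsilyl ether of vinyl carbinol 21 | C=C[C@@H]1[C@@]2(C)CCCC(C)(C)[C@H]2CC[C@@]1(C)O[Si](CC)(CC)CC
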